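**Retrosynthetic overview**
1. Target 9 ⇐ pentamethoxyflavone 8, by cleaving only the 5-OMe (carbonyl-chelation control) in the last step.
2. 8 ⇐ C2–C1' bond: chromone 5 is metalated at C2 to zinc species 7, so the enone β-carbon (normally an acceptor) acts as a β-acylvinyl, homoenolate-type donor toward aryl bromide 6 (Negishi coupling).
3. 5 ⇐ o-hydroxyacetophenone 3 plus one carbon from DMF-DMA (enaminone 4, then pyranone closure).
4. 3 ⇐ 1,2,3,5-tetramethoxybenzene 1 plus acetyl chloride (acylation with in-situ ortho-demethylation).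
5. Ring order: A ring bought; pyranone ring formed in step 2; B ring bought and attached intact in step 3.

Assumption: the target has no stereocentre and no hindered axis, so it is one achiral compound and no stereocontrol is needed. Compounds 1 and 6 and TMPZnCl·LiCl solution are taken as catalogue chemicals.

**Route**

Step 1
Reactants: 1 1,2,3,5-tetramethoxybenzene
Product: 3 2'-hydroxy-3',4',6'-trimethoxyacetophenone, via tetramethoxyacetophenone 2 (not isolated)
Conditions: AcCl (1.2 equiv), AlCl3 (2.2 equiv), CH2Cl2, 0 °C → rt; then ice-water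
Reagents that add atoms: acetyl chloride CC(=O)Cl
Why: Friedel–Crafts acylation at the only free position (C4 and C6 are equivalent), then AlCl3 chelation-controlled demethylation of the ortho methoxy flanked by both the acetyl and a second methoxy (twisted out of plane, most Lewis basic), the resulting aluminium chelate resisting a second cleavage.

Step 2
Reactants: 3 2'-hydroxy-3',4',6'-trimethoxyacetophenone
Product: 5 5,7,8-trimethoxy-4H-chromen-4-one, via enaminone 4 (not isolated)
Conditions: DMF-DMA (2 equiv), toluene, 100 °C; concentrate; then conc. HCl, CH2Cl2, 40 °C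
Reagents that add atoms: N,N-dimethylformamide dimethyl acetal COC(OC)N(C)C
Why: Enaminone condensation at the methyl ketone, then acid-promoted intramolecular oxa-Michael addition–elimination of dimethylamine closes the γ-pyranone (standard enaminone chromone synthesis).

Step 3
Reactants: 5 5,7,8-trimethoxy-4H-chromen-4-one; 6 1-bromo-2,3-dimethoxybenzene
Product: 8 2-(2,3-dimethoxyphenyl)-5,7,8-trimethoxy-4H-chromen-4-one, via chromon-2-ylzinc chloride 7 (not isolated)
Conditions: TMPZnCl·LiCl (1.3 equiv), THF, −30 °C → rt; then 6 (1.2 equiv), Pd(OAc)2 (2 mol%), SPhos (4 mol%), 50 °C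
Reagents that add atoms: none
Why: Directed C–H zincation followed by Negishi cross-coupling: the hindered zinc amide, with no Mg or B Lewis acid present to steer it to C3, removes the most acidic vinylic C2–H next to the ring oxygen, which turns the normally electrophilic enone β-carbon into a β-acylvinyl (d3) zinc nucleophile that is too mild to self-add or ring-open and then couples with the electrophilic carbon of the ortho-methoxy aryl bromide; no stereocentre is formed.

Step 4
Reactants: 8 2-(2,3-dimethoxyphenyl)-5,7,8-trimethoxy-4H-chromen-4-one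
Product: 9 5-hydroxy-2',3',7,8-tetramethoxyflavone
Conditions: BCl3 (1.2 equiv, 1 M in CH2Cl2), CH2Cl2, −78 → 0 °C; then H2O
Reagents that add atoms: none
Why: Chelation-controlled aryl methyl ether cleavage, in which BCl3 bound to the C4 carbonyl reaches only the peri 5-OMe through a six-membered chelate, so that methyl alone is lost at low temperature with about one equivalent; no stereocentre is involved.

**Compound list**
1 | 1,2,3,5-tetramethoxybenzene | COc1cc(OC)c(OC)c(OC)c1 | starting material
2 | 1-(2,3,4,6-tetramethoxyphenyl)ethan-1-one (2',3',4',6'-tetramethoxyacetophenone) | CC(=O)c1c(OC)cc(OC)c(OC)c1OC | intermediate (not isolated)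
3 | 1-(2-hydroxy-3,4,6-trimethoxyphenyl)ethan-1-one (2'-hydroxy-3',4',6'-trimethoxyacetophenone) | CC(=O)c1c(OC)cc(OC)c(OC)c1O | intermediate
4 | (E)-3-(dimethylamino)-1-(2-hydroxy-3,4,6-trimethoxyphenyl)prop-2-en-1-one | CN(C)/C=C/C(=O)c1c(OC)cc(OC)c(OC)c1O | intermediate (not isolated)
5 | 5,7,8-trimethoxy-4H-chromen-4-one | COc1cc(OC)c2c(=O)ccoc2c1OC | intermediate
6 | 1-bromo-2,3-dimethoxybenzene | COc1cccc(Br)c1OC | starting material
7 | chloro(5,7,8-trimethoxy-4-oxo-4H-chromen-2-yl)zinc (LiCl complex) | COc1cc(OC)c2c(=O)cc([Zn]Cl)oc2c1OC | intermediate (not isolated)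
8 | 2-(2,3-dimethoxyphenyl)-5,7,8-trimethoxy-4H-chromen-4-one (2',3',5,7,8-pentamethoxyflavone) | COc1cccc(-c2cc(=O)c3c(OC)cc(OC)c(OC)c3o2)c1OC | intermediate
9 | 2-(2,3-dimethoxyphenyl)-5-hydroxy-7,8-dimethoxy-4H-chromen-4-one (5-hydroxy-2',3',7,8-tetramethoxyflavone) | COc1cccc(-c2cc(=O)c3c(O)cc(OC)c(OC)c3o2)c1OC | target

**Totals**
Total step count: 4. Longest linear sequence: 4 (1 → 3 → 5 → 8 → 9); 6 enters in step 3.

**Three steps most likely to fail, with fallbacks**

Step 3 (highest risk). The 5-OMe/C4=O pocket could bind Li or Zn and divert the base toward C3, and the ortho-methoxy, electron-rich bromide may couple slowly. The fallback sets out from 5 and uses C2 in its native acceptor role. Pd(II)-catalysed conjugate addition of commercial (2,3-dimethoxyphenyl)boronic acid (Pd(TFA)2 5 mol%, 2,2'-bipyridine, NH4PF6, H2O, ClCH2CH2Cl, 60 °C) gives racemic 2-(2,3-dimethoxyphenyl)-5,7,8-trimethoxychroman-4-one F1. Its C2 stereocentre does not matter, because dehydrogenation (I2 10 mol%, DMSO, 120 °C) removes it and gives 8, where the fallback rejoins the route.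

Step 4. The 8-OMe and the 2'-OMe are each the crowded member of a vicinal dioxygenated pair and could also be cleaved, giving diols that are hard to separate. The fallback sets out from 5 and moves the cleavage ahead of the coupling, so the B-ring ethers never meet a Lewis acid. BCl3 (1.1 equiv, CH2Cl2, −78 → 0 °C) on 5 gives 5-hydroxy-7,8-dimethoxy-4H-chromen-4-one F2. MOMCl and iPr2NEt in CH2Cl2 give 7,8-dimethoxy-5-(methoxymethoxy)-4H-chromen-4-one F3. TMPZnCl·LiCl in THF gives chloro[7,8-dimethoxy-5-(methoxymethoxy)-4-oxo-4H-chromen-2-yl]zinc F4, which is not isolated and is coupled with 6 (Pd(OAc)2, SPhos, 50 °C) to 2-(2,3-dimethoxyphenyl)-7,8-dimethoxy-5-(methoxymethoxy)-4H-chromen-4-one F5. Dilute HCl in MeOH at rt removes the acetal and gives 9, where the fallback rejoins the route.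

Step 1. Under AlCl3 at room temperature the other ortho methoxy, the central methoxy of the 2,3,4-triad, or both ortho groups could be cleaved. The fallback sets out from 1, forms the aryl–acyl bond from an aryl anion, and does the ether cleavage separately under kinetic control. Directed ortho-lithiation (n-BuLi, TMEDA, THF, 0 °C) at the C–H flanked by two methoxy groups gives (2,3,4,6-tetramethoxyphenyl)lithium F6. Quenching with N-methoxy-N-methylacetamide (−78 °C → rt, then H2O) gives 2, this time isolated. BCl3 (1.05 equiv, CH2Cl2, −78 °C; then H2O) removes the ortho methyl flanked by the acetyl and the neighbouring methoxy and gives 3, where the fallback rejoins the route.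

**Further compounds**
F1 | step 3 | rac-2-(2,3-dimethoxyphenyl)-5,7,8-trimethoxychroman-4-one | COc1cccc(C2CC(=O)c3c(OC)cc(OC)c(OC)c3O2)c1OC
F2 | step 4 | 5-hydroxy-7,8-dimethoxy-4H-chromen-4-one | COc1cc(O)c2c(=O)ccoc2c1OC
F3 | step 4 | 7,8-dimethoxy-5-(methoxymethoxy)-4H-chromen-4-one | COCOc1cc(OC)c(OC)c2occc(=O)c12
F4 | step 4 | chloro[7,8-dimethoxy-5-(methoxymethoxy)-4-oxo-4H-chromen-2-yl]zinc | COCOc1cc(OC)c(OC)c2oc([Zn]Cl)cc(=O)c12
F5 | step 4 | 2-(2,3-dimethoxyphenyl)-7,8-dimethoxy-5-(methoxymethoxy)-4H-chromen-4-one | COCOc1cc(OC)c(OC)c2oc(-c3cccc(OC)c3OC)cc(=O)c12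
F6 | step 1 | (2,3,4,6-tetramethoxyphenyl)lithium | [Li]c1c(OC)cc(OC)c(OC)c1OC
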